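Rank these flasks by the mean concentration of coupling partner over the run, and reckon that mean first.

| flask | substrate | coupling partner | remark | time |
|---|---|---|---|---|
| alpha | 0.0010 M | 0.89 mM (in portions, 2) | run made earlier; portions every 15 s |  |
| theta | 0.0010 M | 2.1 mM (in portions, 2) | run made earlier; portions every 15 s |  |
| zeta | 0.0010 M | 4.6 mM (in portions, 2) | run made earlier; portions every 15 s |  |
| Saturday's | 0.0010 M | 1.00 mM (in portions, 2) | the portions of coupling partner follow each other after 15 s, the first at the start | 2.5 min |
| Sunday's | 0.0010 M | 4.00 mM | everything together at the start | 2.5 min |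

| run | time / s | bis adduct / % | side product / % |
|---|---|---|---|
| alpha | 15.0 | 0 | 0.5 |
| alpha | 30.0 | 0.9 | 0.2 |
| alpha | 50.0 | 0.8 | 2.2 |
| alpha | 60.0 | 3.3 | 0.4 |
| alpha | 80.0 | 4.8 | 0.9 |
| theta | 10.0 | 0.1 | 0.2 |
| theta | 12.0 | 1.8 | 0 |
| theta | 20.0 | 0.8 | 0 |
| theta | 40.0 | 6.3 | 1.4 |
| theta | 80.0 | 22.4 | 3.5 |
| zeta | 10.0 | 1.5 | 0 |
| zeta | 12.0 | 2.9 | 0 |
| zeta | 20.0 | 8.9 | 0.6 |
| zeta | 40.0 | 28.4 | 0.3 |
| zeta | 80.0 | 60.5 | 4.3 |

(scatter of a reading: 1 percentage point)

- a species is counted by the substrate in it: one side product counts as two

- which one finishes higher in share of bis adduct in all that became bis adduct or side product ("neither" within 2 percentage points) (Saturday's / Sunday's / neither)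
- share of bis adduct in all that became bis adduct or side product, Saturday's
- share of bis adduct in all that became bis adduct or side product, Sunday's

Read bis adduct as the end of two equal steps through an intermediate, since zeta's curve starts flat, with 1.5 % at 10.0 s against 28.4 % at 40.0 s. Let x be rate constant times mean partner times time; then bis adduct is 1 − (1 + x)e^(−x) of the substrate, and partner used is 2 − (2 + x)e^(−x) substrate charges. Solve zeta's 60.5 % at 80.0 s by putting a first x back in, which gives 2.04. Take the charge weighted for the wait for the second portion, subtract used partner over 2, and the mean is 3.43 mM, so the rate constant reads 7.42 /M/s. Theta, the same way, gives x = 0.920 and a mean of 1.49 mM.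

Now multiply side product over bis adduct by mean partner: zeta reads 0.244 mM and theta 0.232 mM, while alpha's side reading lies under the scatter and is set aside. Their mean is my reading of the half-share concentration, the mean partner at which bis adduct and side product would come level, 0.238 mM, a selectivity factor in concentration units; with substrate held at 0.0010 M and for readings up to 2.5 min, I take the share as mean partner over mean partner plus this value.

Draw Sunday's curve: bis adduct leaves with zero slope, is steepest at x = 1, near 33.7 s at full charge, and partner in this two-step reading levels at 2.00 mM. Its mean goes from 3.04 mM to 3.09 mM on the second round, so the share is 92.9 %. Saturday's partner is the limiting reagent; its rounds swing between 0.481 mM and 0.692 mM, so take their middle, 0.587 mM, and the share is 71.1 %.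

The forecast, a little below my figures, names Sunday's, with 70 % and 92 %: “The bis adduct shows an induction period, so I read this as two steps”.

The flask gives Sunday's, with 69.1 % for Saturday's and 93.8 % for Sunday's.

    coupling partner + mono adduct → bis adduct (k = 5.94 /M/s)
    substrate + bis adduct → side product (k = 6.23 /M/s)
    substrate + coupling partner → mono adduct (k = 12.0 /M/s)

 Read Sunday's flask at 40 s instead: the mean goes from 3.49 mM to 3.54 mM, and the half-share concentration turns that into a share of 93.7 %. That flask gives 93.5 %, with bis adduct at 29.2 % and mono adduct at 49.4 %.

The numbers in the tables are calculated from invented constants; the scatter is artificial.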